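## Structural features

The target is a 4-arylflavan-3-ol: a chroman (benzo ring A fused to pyran ring C) that carries a catechol (ring B) on C2, a hydroxyl on C3 and a 2,4-dihydroxy-3-methoxyphenyl group (ring D) on C4. Ring A is a 5-deoxy, resorcinol-type ring with oxygen only on C7 and C8a (the ring oxygen O1) and carbon on C4a. C2, C3 and C4 form a contiguous stereotriad, (2R,3S,4S), with ring B and the C3 hydroxyl trans and the C3 hydroxyl and ring D cis. C4 is a doubly benzylic methine flanked by two electron-rich arenes, and C2 is a benzylic ether carbon para to a ring B oxygen. Both centers ionise easily, and the five free phenols are air-sensitive, so the polyphenol can only be unveiled at the very end. One of the six phenolic oxygens is a methyl ether that must survive, so every other oxygen has to carry a group removable without Lewis acids. The real difficulty is the 3,4-cis placement of ring D: cationic arylation at C4 favours the 3,4-trans arrangement and gives no reliable facial control. The key step exploits the fact that ring A is a 2-alkyl-5-oxyphenol (carbon at C4a, oxygen at C8a and C7), which is exactly what a vinylketene and an oxygenated alkyne assemble; ring A can therefore be grown onto a finished stereotriad in which C4 is only an allylic carbon.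

## Logic of the disconnections

31 back to 30 and 29. Only protecting-group bonds are cut: five O–benzyl bonds of 30 and the aryl O–Si bond of 29. Benzyl is used because hydrogenolysis leaves the methyl ether untouched and lets the oxidisable phenols appear in the last flask. The demand is that hydrogenolysis spares the benzylic C2–O1 and C4–aryl bonds.

29 back to 28 and 27. The O1–C2 bond of ring C is cut. This opens the ring to a chain in which C2 is an ordinary secondary carbinol and O1 is the phenol that the annulation liberates. Closure by SN2 etherification inverts C2, so 28 must carry the C2 epimer (2,3-syn in the chain). The C2 silyl ether of 27 must also be removable without touching the aryl silyl ether or ionising C2; a triethylsilyl ether is chosen for this.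

27 back to 21 and 22. Four ring A bonds are cut: C5–C6, C6–C7, C8–C8a and C4a–C8a. Ring A is reduced to a four-carbon diazo enone terminus and a two-carbon siloxyalkyne, and no arene ever has to be attached to C4 as a cation. The forward step must deliver one regioisomer, run without acid, base or metal so that the allylic C4 center survives, and excite the diazo ketone in the presence of six aryl ether chromophores.

21 back to 19 and 18. The C=N2 unit is cut back to a methyl ketone, and the C4a=C5 enone olefin is traced by alkylidene exchange to the propenyl group of 18. The diazo group is put on by deacylative transfer. Acylation of a diazoalkane by an enoyl chloride is not used because that reagent is hazardous and adds as a dipole to the conjugated double bond. The demands are enolisation at the methyl group only and metathesis at a hindered internal olefin.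

18 back to 17, then to 13 and 15 (through 16). The C2–aryl bond to ring B is cut. Chelation-controlled addition of an aryl nucleophile to the α-benzyloxy aldehyde gives the 2,3-syn alcohol directly. Reduction of the corresponding α-benzyloxy aryl ketone would, under the same chelation, give the 2,3-anti epimer, which is wrong for a closure with inversion. The demand is chelate control and a configurationally stable aldehyde.

13 back to 12 and 9. The C3–C4 bond is cut, with the allylic C–O bond re-formed. One carbinol stereocenter then controls both C3 and C4 through a chair sigmatropic transition state, and the E olefin needed later appears for free. The olefin of 9 has to be Z: with the chelated glycolate enolate an E olefin would give the 3,4-syn pair, which is the 4α series. The demands are clean enolate geometry and a chair transition state.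

9 back to 7 and 8, 7 back to 6, 6 back to 4 and 5, 4 back to 3, 3 back to 1 and 2; 15 back to 14 and 2. The ester C–O bond, the aryl–alkyne bond, the aryl–iodine bond and the benzyl ether bonds are cut. These cuts end at 1, 14, 8, 5 and 2, of which 5 carries the only stereocenter brought in from outside. The demands are Z-selective semi-hydrogenation and iodination at C4 of 3.

## Other disconnections considered

Alternative 1: The cut is C3–C4 together with the O1–C2 acyl bond. Ring C is made as the lactone A1 from the ortho-quinone methide A2 and a carbene-bound benzyloxyketene enolate. In the forward step a chiral N-heterocyclic carbene generates the enolate, its C3 adds to C4 of A2 formed in the flask, and the ring A phenoxide acylates to release the catalyst.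
- In its favour: the step is catalytic, enantioselective and convergent, it sets C3 and C4 together in the cis sense, and rings A and D are bought as arenes.
- Against it here: A1 lacks ring B and the C2 stereocenter. The lactone carbonyl would have to take up an aryl nucleophile and then lose the anomeric oxygen reductively through an oxocarbenium ion. That is acid chemistry next to the doubly benzylic C4, with risks of ionisation, elimination to a flav-3-ene and uncertain 2,3-trans delivery of hydride. The C3 hydrogen of the cis lactone is also acidic under the basic conditions, and A2 with its electron-rich aryl terminus tends to oligomerise.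
- Comparison: on convergence, catalytic control of absolute configuration and steps up to the bicyclic core, alternative 1 is the better plan. On mechanism it exchanges a substrate-controlled pericyclic step for a catalyst-controlled polar one, which is equal in principle. On the C2 problem the chosen plan is safer, because C2 is set by two well-understood operations (chelate addition, inversion) and no cation is generated beside C4.

Alternative 2: The cut is C4–C4a. Ring C is closed when ring A of the aryl ether A4 attacks C4 of its cis-epoxide through C4a to give A3.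
- In its favour: one step closes ring C and frees the C3 hydroxyl, so C3 needs no protecting group. Inversion at C4 of a cis-epoxide leads in principle to the 3,4-cis product, ring A is a purchased phenol, and A3 is only two deprotections from the target.
- Against it here: C4 is benzylic to ring D. Even with the pivalates the acid-promoted opening has strong SN1 character, which would erode the inversion and lead toward the 3,4-trans series. Hydride shift to a ketone competes, an ortho pivalate carbonyl can participate and return retention, and ring A can attack through either carbon ortho to O1 (7-oxy against 5-oxy products). The enantiopure cis-epoxide next to the C2 ether center is itself a demanding intermediate, and the pivalate switch costs separate protection and removal.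
- Comparison: on directness of ring C formation and on the number of steps after the key step, alternative 2 is the better plan. On use of a purchased ring A the two are at least equal. On stereochemical security at C4, the center that defines the 4β series, the chosen plan is stronger, because C4 is fixed by a sigmatropic shift and never becomes cationic.

Alternative 3: The cut is O1–C8a. The bromo alcohol A6 is cyclised with CuI (monovalent copper), 1,10-phenanthroline and Cs2CO3 to the hexabenzyl ether A5.
- In its favour: no stereocenter is touched, so C2 is made in its final configuration, and the required 2,3-anti chain alcohol is the natural product of chelation-controlled ketone reduction. Ring A comes from a simple bromoarene, no diazo compound or lamp is needed, and A5 is one hydrogenolysis from the target.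
- Against it here: A6 already contains C4 as a methine bearing two different electron-rich aryl groups with defined configuration relative to C3, and the ring closure does nothing to create it. The allylic-transfer logic used in the chosen plan cannot place a second aryl group on C4 directly, so a separate asymmetric arylation would be needed. The coupling of a hindered secondary alkoxide with an ortho-substituted aryl bromide needs heat and base, with risks of benzyloxide elimination and hydrodebromination.
- Comparison: on the endgame (one step against four), on operational safety and on robustness of the ring-closing mechanism, alternative 3 is the better plan, and on C2 control it is at least equal. On the central structural problem, the 3,4-cis diaryl methine, it offers no built-in solution, whereas the chosen plan solves C3 and C4 in one rearrangement and pays for it with a longer sequence and a photochemical step.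

Key step: step 13

Assumption: (triisopropylsiloxy)acetylene 22 is treated as a purchasable silyl ynol ether; where it is not stocked, the usual access is O-silylation of the corresponding lithium ynolate with i-Pr3SiOTf.

## Route

Step 1
Reactants: 1 2-methoxyresorcinol; 2 benzyl bromide
Product: 3 1,3-bis(benzyloxy)-2-methoxybenzene
Conditions: 2 (2.2 equiv), K2CO3, DMF, rt
Reagents that add atoms: benzyl bromide (BrCc1ccccc1)
Why: Williamson etherification of both phenols, which consumes two equivalents of 2: the first is the reactant and the second is the reagent entered above. Benzyl is chosen because it can later be removed by hydrogenolysis while the methyl ether of ring D stays.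

Step 2
Reactants: 3 1,3-bis(benzyloxy)-2-methoxybenzene
Product: 4 1,3-bis(benzyloxy)-4-iodo-2-methoxybenzene
Conditions: N-iodosuccinimide, CF3CO2H (cat.), MeCN, 0 °C to rt
Reagents that add atoms: N-iodosuccinimide (O=C1CCC(=O)N1I)
Why: Electrophilic aromatic iodination; C4 is ortho to one benzyloxy group and para to the other, whereas C5 is meta to both, so mono-iodination at C4 is expected.

Step 3
Reactants: 4 1,3-bis(benzyloxy)-4-iodo-2-methoxybenzene; 5 (S)-but-3-yn-2-ol
Product: 6 (S)-4-[2,4-bis(benzyloxy)-3-methoxyphenyl]but-3-yn-2-ol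
Conditions: PdCl2(PPh3)2 (cat.), CuI (cat.), Et3N, THF, rt
Reagents that add atoms: none
Why: Sonogashira coupling of an aryl iodide with a terminal alkyne; the free propargylic alcohol is tolerated and its stereocenter, the only one brought in from outside, is not involved.

Step 4
Reactants: 6 (S)-4-[2,4-bis(benzyloxy)-3-methoxyphenyl]but-3-yn-2-ol
Product: 7 (2S,3Z)-4-[2,4-bis(benzyloxy)-3-methoxyphenyl]but-3-en-2-ol
Conditions: H2 (1 atm), Pd/CaCO3 poisoned with Pb(OAc)2 (Lindlar catalyst), quinoline, EtOAc, rt
Reagents that add atoms: none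
Why: Lindlar semi-hydrogenation adds H2 syn to the alkyne and gives the Z olefin; benzyl ethers are not cleaved on the poisoned catalyst.

Step 5
Reactants: 7 (2S,3Z)-4-[2,4-bis(benzyloxy)-3-methoxyphenyl]but-3-en-2-ol; 8 benzyloxyacetic acid
Product: 9 (2S,3Z)-4-[2,4-bis(benzyloxy)-3-methoxyphenyl]but-3-en-2-yl 2-(benzyloxy)acetate
Conditions: N,N'-dicyclohexylcarbodiimide, 4-(dimethylamino)pyridine (cat.), CH2Cl2, 0 °C to rt
Reagents that add atoms: none
Why: Steglich esterification under neutral conditions, which avoids ionisation of the electron-rich allylic alcohol; the carbinol configuration is retained.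

Step 6
Reactants: 9 (2S,3Z)-4-[2,4-bis(benzyloxy)-3-methoxyphenyl]but-3-en-2-yl 2-(benzyloxy)acetate
Product: 12 (2S,3R,4E)-2-(benzyloxy)-3-[2,4-bis(benzyloxy)-3-methoxyphenyl]hex-4-en-1-ol, via silyl ketene acetal 10 (not isolated), via trimethylsilyl ester 11 (not isolated)
Conditions: LiN(SiMe3)2, Me3SiCl, Et3N, THF, −78 °C to rt; volatiles removed; then LiAlH4 (excess), THF, 0 °C
Reagents that add atoms: chlorotrimethylsilane (C[Si](C)(C)Cl)
Why: Ireland–Claisen rearrangement followed by hydride reduction of silyl ester 11 without isolation, so that the Me3Si group sits in 10 and 11 only and 12 carries no silicon. Lithium chelation between the enolate oxygen and the benzyloxy group fixes the (Z)-ketene acetal 10, and the chair transition state places the benzyloxy group and the carbinol methyl equatorial and the Z-aryl group axial, so the new C–C bond forms suprafacially from the (S)-carbinol. This gives the 3,4-anti pair (flavan C3 S, flavan C4 R in these open-chain compounds) and the E olefin; an E-configured ester would give the syn pair instead.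

Step 7
Reactants: 12 (2S,3R,4E)-2-(benzyloxy)-3-[2,4-bis(benzyloxy)-3-methoxyphenyl]hex-4-en-1-ol
Product: 13 (2S,3R,4E)-2-(benzyloxy)-3-[2,4-bis(benzyloxy)-3-methoxyphenyl]hex-4-enal
Conditions: Dess–Martin periodinane, NaHCO3, CH2Cl2, 0 °C to rt
Reagents that add atoms: none
Why: Dess–Martin oxidation of a primary alcohol under buffered, non-basic conditions, so the α-benzyloxy stereocenter should not epimerise; the aldehyde is used at once.

Step 8
Reactants: 14 4-bromocatechol; 2 benzyl bromide
Product: 15 1,2-bis(benzyloxy)-4-bromobenzene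
Conditions: 2 (2.2 equiv), K2CO3, DMF, rt
Reagents that add atoms: benzyl bromide (BrCc1ccccc1)
Why: Williamson etherification of both catechol hydroxyls, which consumes two equivalents of 2: the first is the reactant and the second is the reagent entered above. This gives the ring B building block in the same protecting group as the rest.

Step 9
Reactants: 15 1,2-bis(benzyloxy)-4-bromobenzene; 13 (2S,3R,4E)-2-(benzyloxy)-3-[2,4-bis(benzyloxy)-3-methoxyphenyl]hex-4-enal
Product: 17 (1S,2S,3R,4E)-2-(benzyloxy)-1-[3,4-bis(benzyloxy)phenyl]-3-[2,4-bis(benzyloxy)-3-methoxyphenyl]hex-4-en-1-ol, via arylmagnesium bromide 16 (not isolated)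
Conditions: 15, Mg, THF, rt; then 13, MgBr2·OEt2, CH2Cl2, −78 °C
Reagents that add atoms: magnesium ([Mg])
Why: Grignard formation (the magnesium is carried by 16 only and leaves as a salt on work-up) and Cram-chelate addition to an α-alkoxy aldehyde. Magnesium bridges the aldehyde oxygen and the benzyloxy oxygen, and the aryl group enters from the face of the chelate opposite the C3 substituent of 13 (the future flavan C4), which gives the 1,2-syn (1S) alcohol. This is deliberately the C2 epimer of the target, as required for ring closure with inversion.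

Step 10
Reactants: 17 (1S,2S,3R,4E)-2-(benzyloxy)-1-[3,4-bis(benzyloxy)phenyl]-3-[2,4-bis(benzyloxy)-3-methoxyphenyl]hex-4-en-1-ol
Product: 18 [(1S,2S,3R,4E)-2-(benzyloxy)-1-[3,4-bis(benzyloxy)phenyl]-3-[2,4-bis(benzyloxy)-3-methoxyphenyl]hex-4-en-1-yl]oxy(triethyl)silane
Conditions: Et3SiOTf, 2,6-lutidine, CH2Cl2, −78 to 0 °C
Reagents that add atoms: triethylsilyl trifluoromethanesulfonate (CC[Si](CC)(CC)OS(=O)(=O)C(F)(F)F)
Why: Silylation of a hindered secondary alcohol with a silyl triflate. Triethylsilyl is chosen over a bulkier silyl group because it can later be removed with buffered HF without touching the aryl silyl ether and without generating a cation at the electron-rich benzylic C2.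

Step 11
Reactants: 18 [(1S,2S,3R,4E)-2-(benzyloxy)-1-[3,4-bis(benzyloxy)phenyl]-3-[2,4-bis(benzyloxy)-3-methoxyphenyl]hex-4-en-1-yl]oxy(triethyl)silane
Product: 19 (3E,5R,6S,7S)-6-(benzyloxy)-7-[3,4-bis(benzyloxy)phenyl]-5-[2,4-bis(benzyloxy)-3-methoxyphenyl]-7-(triethylsilyloxy)hept-3-en-2-one
Conditions: but-3-en-2-one (5 equiv), RuCl2(H2IMes)(=CH-C6H4-2-O-i-Pr) (second-generation Hoveyda–Grubbs catalyst, 10 mol %), CH2Cl2, 40 °C
Reagents that add atoms: but-3-en-2-one (CC(=O)C=C)
Why: Olefin cross-metathesis: the propenyl group exchanges its ethylidene end for the acetylmethylidene unit with loss of propene. The electron-poor partner homodimerises slowly and gives the E enone, and no sp3 center is touched.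

Step 12
Reactants: 19 (3E,5R,6S,7S)-6-(benzyloxy)-7-[3,4-bis(benzyloxy)phenyl]-5-[2,4-bis(benzyloxy)-3-methoxyphenyl]-7-(triethylsilyloxy)hept-3-en-2-one
Product: 21 (3E,5R,6S,7S)-6-(benzyloxy)-7-[3,4-bis(benzyloxy)phenyl]-5-[2,4-bis(benzyloxy)-3-methoxyphenyl]-1-diazo-7-(triethylsilyloxy)hept-3-en-2-one, via trifluoroacetyl diketone 20 (not isolated)
Conditions: LiN(SiMe3)2, THF, −78 °C; CF3CO2CH2CF3; aq NH4Cl; then 4-AcNHC6H4SO2N3, Et3N, H2O, MeCN, rt
Reagents that add atoms: 4-acetamidobenzenesulfonyl azide (CC(=O)Nc1ccc(cc1)S(=O)(=O)N=[N+]=[N-]); 2,2,2-trifluoroethyl trifluoroacetate (O=C(OCC(F)(F)F)C(F)(F)F)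
Why: Detrifluoroacetylative (deacylative Regitz-type) diazo transfer: the kinetic enolate of the methyl group is trifluoroacetylated, and the activated 1,3-dicarbonyl 20 takes the diazo group from the sulfonyl azide and loses the trifluoroacetyl group, which is therefore present in 20 only. This makes the diazo enone without diazomethane and without a dipolar cycloaddition to the conjugated double bond; kinetic deprotonation at −78 °C leaves the γ-position (C4) alone.

Step 13
Reactants: 21 (3E,5R,6S,7S)-6-(benzyloxy)-7-[3,4-bis(benzyloxy)phenyl]-5-[2,4-bis(benzyloxy)-3-methoxyphenyl]-1-diazo-7-(triethylsilyloxy)hept-3-en-2-one; 22 (triisopropylsiloxy)acetylene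
Product: 27 2-[(1R,2S,3S)-2-(benzyloxy)-3-[3,4-bis(benzyloxy)phenyl]-1-[2,4-bis(benzyloxy)-3-methoxyphenyl]-3-(triethylsilyloxy)propyl]-5-(triisopropylsilyloxy)phenol, via vinylketene 23 (not isolated), via siloxycyclobutenone 24 (not isolated), via dienylketene 25 (not isolated), via cyclohexadienone 26 (not isolated)
Conditions: 22 (2 equiv), hν (365 nm), ClCH2CH2Cl, rt; then 80 °C
Reagents that add atoms: none
Why: Light at 365 nm is absorbed mainly by the diazo enone, since the aryl ethers are transparent at that wavelength; N2 is lost and the alkenyl group migrates (photochemical Wolff rearrangement, forming C5–C6) to give vinylketene 23. The ketene adds across the electron-rich alkyne of 22 in a regiospecific (2+2) cycloaddition, in which the nucleophilic CH carbon of 22 bonds to the ketene carbonyl carbon (C8–C8a) and the oxygen-bearing carbon bonds to C6 (C6–C7), giving 24. Warming opens 24 reversibly by a conrotatory 4-electron electrocyclic reaction to dienylketene 25, and the isomer with the alkenyl group turned inward closes ring A by a thermal disrotatory 6-electron electrocyclisation (C4a–C8a) to 26, which tautomerises to phenol 27. The closest known reaction type is the benzannulation of α-diazo enones with siloxyalkynes (Danheiser benzannulation). No stereocenter is created: the sp3 centers of 24 and 26 are transient, and C4, C3 and C2 are spectators. The step needs regiocontrol, which the polarity match of ketene and ynol ether secures, and survival of the allylic C4 center, which the absence of acid, base and metal secures. Capture of 23 by 22 must outrun ketene dimerisation and acylation of the product phenol, which the excess of 22 and moderate dilution favour.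

Step 14
Reactants: 27 2-[(1R,2S,3S)-2-(benzyloxy)-3-[3,4-bis(benzyloxy)phenyl]-1-[2,4-bis(benzyloxy)-3-methoxyphenyl]-3-(triethylsilyloxy)propyl]-5-(triisopropylsilyloxy)phenol
Product: 28 2-[(1R,2S,3S)-2-(benzyloxy)-3-[3,4-bis(benzyloxy)phenyl]-1-[2,4-bis(benzyloxy)-3-methoxyphenyl]-3-hydroxypropyl]-5-(triisopropylsilyloxy)phenol
Conditions: HF·pyridine, pyridine, THF, 0 °C
Reagents that add atoms: none
Why: Buffered HF cleaves the alkyl triethylsilyl ether much faster than the bulky aryl triisopropylsilyl ether, and the medium is too weakly acidic to ionise the benzylic C2–O bond, so C2 keeps its configuration.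

Step 15
Reactants: 28 2-[(1R,2S,3S)-2-(benzyloxy)-3-[3,4-bis(benzyloxy)phenyl]-1-[2,4-bis(benzyloxy)-3-methoxyphenyl]-3-hydroxypropyl]-5-(triisopropylsilyloxy)phenol
Product: 29 (2R,3S,4R)-3-(benzyloxy)-2-[3,4-bis(benzyloxy)phenyl]-4-[2,4-bis(benzyloxy)-3-methoxyphenyl]-7-(triisopropylsilyloxy)chromane
Conditions: PPh3, i-PrO2CN=NCO2i-Pr, THF (0.01 M), 0 °C to rt
Reagents that add atoms: none
Why: Intramolecular Mitsunobu etherification: the C2 hydroxyl is activated on phosphorus and displaced by the ortho phenol in a 6-exo SN2 closure of the O1–C2 bond. Inversion turns the (S)-carbinol into the (2R) center and gives the 2,3-trans ring; C3 and C4 are not involved (the C4 descriptor reads R here only because the benzyl ethers change the priorities).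

Step 16
Reactants: 29 (2R,3S,4R)-3-(benzyloxy)-2-[3,4-bis(benzyloxy)phenyl]-4-[2,4-bis(benzyloxy)-3-methoxyphenyl]-7-(triisopropylsilyloxy)chromane
Product: 30 (2R,3S,4R)-3-(benzyloxy)-2-[3,4-bis(benzyloxy)phenyl]-4-[2,4-bis(benzyloxy)-3-methoxyphenyl]chroman-7-ol
Conditions: Bu4NF, AcOH, THF, 0 °C
Reagents that add atoms: none
Why: Fluoride cleavage of an aryl silyl ether; the acetic acid buffer keeps the liberated phenoxide from acting as a base on the chroman.

Step 17
Reactants: 30 (2R,3S,4R)-3-(benzyloxy)-2-[3,4-bis(benzyloxy)phenyl]-4-[2,4-bis(benzyloxy)-3-methoxyphenyl]chroman-7-ol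
Product: 31 4beta-(2,4-dihydroxy-3-methoxyphenyl)fisetinidol
Conditions: H2 (1 atm), Pd(OH)2/C, EtOAc–MeOH, rt
Reagents that add atoms: none
Why: Catalytic hydrogenolysis of the five benzyl ethers under neutral conditions. The methyl ether and the ring ether should be retained, and the product is isolated by filtration and evaporation under inert gas.

## Compound list

1 | 2-methoxyresorcinol | COc1c(O)cccc1O | starting material
2 | benzyl bromide | BrCc1ccccc1 | starting material
3 | 1,3-bis(benzyloxy)-2-methoxybenzene | COc1c(OCc2ccccc2)cccc1OCc1ccccc1 | intermediate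
4 | 1,3-bis(benzyloxy)-4-iodo-2-methoxybenzene | COc1c(OCc2ccccc2)ccc(I)c1OCc1ccccc1 | intermediate
5 | (S)-but-3-yn-2-ol | C[C@H](O)C#C | starting material
6 | (S)-4-[2,4-bis(benzyloxy)-3-methoxyphenyl]but-3-yn-2-ol | C[C@H](O)C#Cc1ccc(OCc2ccccc2)c(OC)c1OCc1ccccc1 | intermediate
7 | (2S,3Z)-4-[2,4-bis(benzyloxy)-3-methoxyphenyl]but-3-en-2-ol | C[C@H](O)/C=C\c1ccc(OCc2ccccc2)c(OC)c1OCc1ccccc1 | intermediate
8 | benzyloxyacetic acid | OC(=O)COCc1ccccc1 | starting material
9 | (2S,3Z)-4-[2,4-bis(benzyloxy)-3-methoxyphenyl]but-3-en-2-yl 2-(benzyloxy)acetate | C[C@H](OC(=O)COCc1ccccc1)/C=C\c1ccc(OCc2ccccc2)c(OC)c1OCc1ccccc1 | intermediate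
10 | (Z)-trimethylsilyl ketene acetal of 9 (benzyloxy cis to silyloxy) | C[C@H](O/C(O[Si](C)(C)C)=C/OCc1ccccc1)/C=C\c1ccc(OCc2ccccc2)c(OC)c1OCc1ccccc1 | intermediate
11 | trimethylsilyl (2S,3R,4E)-2-(benzyloxy)-3-[2,4-bis(benzyloxy)-3-methoxyphenyl]hex-4-enoate | COc1c(OCc4ccccc4)ccc([C@@H](/C=C/C)[C@H](OCc4ccccc4)C(=O)O[Si](C)(C)C)c1OCc4ccccc4 | intermediate
12 | (2S,3R,4E)-2-(benzyloxy)-3-[2,4-bis(benzyloxy)-3-methoxyphenyl]hex-4-en-1-ol | COc1c(OCc4ccccc4)ccc([C@@H](/C=C/C)[C@H](OCc4ccccc4)CO)c1OCc4ccccc4 | intermediate
13 | (2S,3R,4E)-2-(benzyloxy)-3-[2,4-bis(benzyloxy)-3-methoxyphenyl]hex-4-enal | COc1c(OCc4ccccc4)ccc([C@@H](/C=C/C)[C@H](OCc4ccccc4)C=O)c1OCc4ccccc4 | intermediate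
14 | 4-bromocatechol | Oc1ccc(Br)cc1O | starting material
15 | 1,2-bis(benzyloxy)-4-bromobenzene | Brc1ccc(OCc2ccccc2)c(OCc2ccccc2)c1 | intermediate
16 | [3,4-bis(benzyloxy)phenyl]magnesium bromide | Br[Mg]c1ccc(OCc2ccccc2)c(OCc2ccccc2)c1 | intermediate
17 | (1S,2S,3R,4E)-2-(benzyloxy)-1-[3,4-bis(benzyloxy)phenyl]-3-[2,4-bis(benzyloxy)-3-methoxyphenyl]hex-4-en-1-ol | COc1c(OCc4ccccc4)ccc([C@@H](/C=C/C)[C@H](OCc4ccccc4)[C@@H](O)c3ccc(OCc4ccccc4)c(OCc4ccccc4)c3)c1OCc4ccccc4 | intermediate
18 | [(1S,2S,3R,4E)-2-(benzyloxy)-1-[3,4-bis(benzyloxy)phenyl]-3-[2,4-bis(benzyloxy)-3-methoxyphenyl]hex-4-en-1-yl]oxy(triethyl)silane | COc1c(OCc4ccccc4)ccc([C@@H](/C=C/C)[C@H](OCc4ccccc4)[C@@H](O[Si](CC)(CC)CC)c3ccc(OCc4ccccc4)c(OCc4ccccc4)c3)c1OCc4ccccc4 | intermediate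
19 | (3E,5R,6S,7S)-6-(benzyloxy)-7-[3,4-bis(benzyloxy)phenyl]-5-[2,4-bis(benzyloxy)-3-methoxyphenyl]-7-(triethylsilyloxy)hept-3-en-2-one | COc1c(OCc4ccccc4)ccc([C@@H](/C=C/C(C)=O)[C@H](OCc4ccccc4)[C@@H](O[Si](CC)(CC)CC)c3ccc(OCc4ccccc4)c(OCc4ccccc4)c3)c1OCc4ccccc4 | intermediate
20 | (5E,7R,8S,9S)-8-(benzyloxy)-9-[3,4-bis(benzyloxy)phenyl]-7-[2,4-bis(benzyloxy)-3-methoxyphenyl]-1,1,1-trifluoro-9-(triethylsilyloxy)non-5-ene-2,4-dione | COc1c(OCc4ccccc4)ccc([C@@H](/C=C/C(=O)CC(=O)C(F)(F)F)[C@H](OCc4ccccc4)[C@@H](O[Si](CC)(CC)CC)c3ccc(OCc4ccccc4)c(OCc4ccccc4)c3)c1OCc4ccccc4 | intermediate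
21 | (3E,5R,6S,7S)-6-(benzyloxy)-7-[3,4-bis(benzyloxy)phenyl]-5-[2,4-bis(benzyloxy)-3-methoxyphenyl]-1-diazo-7-(triethylsilyloxy)hept-3-en-2-one | COc1c(OCc4ccccc4)ccc([C@@H](/C=C/C(=O)C=[N+]=[N-])[C@H](OCc4ccccc4)[C@@H](O[Si](CC)(CC)CC)c3ccc(OCc4ccccc4)c(OCc4ccccc4)c3)c1OCc4ccccc4 | intermediate
22 | (triisopropylsiloxy)acetylene | C#CO[Si](C(C)C)(C(C)C)C(C)C | starting material
23 | (3E,5R,6S,7S)-6-(benzyloxy)-7-[3,4-bis(benzyloxy)phenyl]-5-[2,4-bis(benzyloxy)-3-methoxyphenyl]-7-(triethylsilyloxy)hepta-1,3-dien-1-one (vinylketene) | COc1c(OCc4ccccc4)ccc([C@@H](/C=C/C=C=O)[C@H](OCc4ccccc4)[C@@H](O[Si](CC)(CC)CC)c3ccc(OCc4ccccc4)c(OCc4ccccc4)c3)c1OCc4ccccc4 | intermediate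
24 | 4-[(1E,3R,4S,5S)-4-(benzyloxy)-5-[3,4-bis(benzyloxy)phenyl]-3-[2,4-bis(benzyloxy)-3-methoxyphenyl]-5-(triethylsilyloxy)pent-1-en-1-yl]-3-(triisopropylsilyloxy)cyclobut-2-en-1-one (both ring epimers) | COc1c(OCc4ccccc4)ccc([C@@H](/C=C/C2C(=O)C=C2O[Si](C(C)C)(C(C)C)C(C)C)[C@H](OCc4ccccc4)[C@@H](O[Si](CC)(CC)CC)c3ccc(OCc4ccccc4)c(OCc4ccccc4)c3)c1OCc4ccccc4 | intermediate
25 | (5E,7R,8S,9S)-8-(benzyloxy)-9-[3,4-bis(benzyloxy)phenyl]-7-[2,4-bis(benzyloxy)-3-methoxyphenyl]-9-(triethylsilyloxy)-3-(triisopropylsilyloxy)nona-1,3,5-trien-1-one (dienylketene) | COc1c(OCc4ccccc4)ccc([C@@H](/C=C/C=C(O[Si](C(C)C)(C(C)C)C(C)C)C=C=O)[C@H](OCc4ccccc4)[C@@H](O[Si](CC)(CC)CC)c3ccc(OCc4ccccc4)c(OCc4ccccc4)c3)c1OCc4ccccc4 | intermediate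
26 | 6-[(1R,2S,3S)-2-(benzyloxy)-3-[3,4-bis(benzyloxy)phenyl]-1-[2,4-bis(benzyloxy)-3-methoxyphenyl]-3-(triethylsilyloxy)propyl]-3-(triisopropylsilyloxy)cyclohexa-2,4-dien-1-one (both ring epimers) | COc1c(OCc4ccccc4)ccc([C@@H](C2C=CC(O[Si](C(C)C)(C(C)C)C(C)C)=CC2=O)[C@H](OCc4ccccc4)[C@@H](O[Si](CC)(CC)CC)c3ccc(OCc4ccccc4)c(OCc4ccccc4)c3)c1OCc4ccccc4 | intermediate
27 | 2-[(1R,2S,3S)-2-(benzyloxy)-3-[3,4-bis(benzyloxy)phenyl]-1-[2,4-bis(benzyloxy)-3-methoxyphenyl]-3-(triethylsilyloxy)propyl]-5-(triisopropylsilyloxy)phenol | COc1c(OCc4ccccc4)ccc([C@@H](c3ccc(O[Si](C(C)C)(C(C)C)C(C)C)cc3O)[C@H](OCc4ccccc4)[C@@H](O[Si](CC)(CC)CC)c3ccc(OCc4ccccc4)c(OCc4ccccc4)c3)c1OCc4ccccc4 | intermediate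
28 | 2-[(1R,2S,3S)-2-(benzyloxy)-3-[3,4-bis(benzyloxy)phenyl]-1-[2,4-bis(benzyloxy)-3-methoxyphenyl]-3-hydroxypropyl]-5-(triisopropylsilyloxy)phenol | COc1c(OCc4ccccc4)ccc([C@@H](c3ccc(O[Si](C(C)C)(C(C)C)C(C)C)cc3O)[C@H](OCc4ccccc4)[C@@H](O)c3ccc(OCc4ccccc4)c(OCc4ccccc4)c3)c1OCc4ccccc4 | intermediate
29 | (2R,3S,4R)-3-(benzyloxy)-2-[3,4-bis(benzyloxy)phenyl]-4-[2,4-bis(benzyloxy)-3-methoxyphenyl]-7-(triisopropylsilyloxy)chromane | COc1c(OCc4ccccc4)ccc([C@H]2c3ccc(O[Si](C(C)C)(C(C)C)C(C)C)cc3O[C@H](c3ccc(OCc4ccccc4)c(OCc4ccccc4)c3)[C@H]2OCc4ccccc4)c1OCc4ccccc4 | intermediate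
30 | (2R,3S,4R)-3-(benzyloxy)-2-[3,4-bis(benzyloxy)phenyl]-4-[2,4-bis(benzyloxy)-3-methoxyphenyl]chroman-7-ol | COc1c(OCc4ccccc4)ccc([C@H]2c3ccc(O)cc3O[C@H](c3ccc(OCc4ccccc4)c(OCc4ccccc4)c3)[C@H]2OCc4ccccc4)c1OCc4ccccc4 | intermediate
31 | 4beta-(2,4-dihydroxy-3-methoxyphenyl)fisetinidol [(2R,3S,4S)-2-(3,4-dihydroxyphenyl)-4-(2,4-dihydroxy-3-methoxyphenyl)chromane-3,7-diol] | COc1c(O)ccc([C@H]2c3ccc(O)cc3O[C@H](c3ccc(O)c(O)c3)[C@H]2O)c1O | target

## Step count and least certain steps

Total: 17 steps. Longest linear sequence: 16 steps (steps 1–7 and 9–17, from 1 to 31); step 8 is the branch that supplies ring B.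

Step 13 (key step). The most likely failure is incomplete capture of the vinylketene by the ynol ether (ketene dimerisation, acylation of the product phenol). Further risks are inner-filter absorption and secondary photoreactions of the six aryl ether chromophores, and slow opening and closure of the crowded cyclobutenone next to the fully substituted chain. The fallback changes the order of events so that the annulation runs on a smaller substrate without ring B and without the benzylic silyl ether. It sets out from 13, which is converted with HC(OMe)3 and a trace of pyridinium tosylate into the dimethyl acetal F1. Cross-metathesis with but-3-en-2-one gives the enone acetal F2, deacylative diazo transfer gives the diazo enone acetal F3, and the same photochemical annulation with 22 gives the ring A phenol acetal F4. Aqueous acetic acid then releases the aldehyde, which closes onto the phenol as the lactol F5, and chelation-controlled addition of an excess of 16 to F5 returns to the route at 28.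

Step 11. The most likely failure is sluggish metathesis, because the olefin is internal and sits next to the crowded C4 methine. The catalyst may decompose before turnover, or move the double bond into conjugation with ring D. The fallback replaces metathesis by cleavage and olefination. It sets out from 18, which is cleaved with OsO4 (cat.) and NaIO4 in the presence of 2,6-lutidine to the α-aryl aldehyde F6. Without storage, F6 is treated with the neutral stabilised ylide 1-(triphenylphosphoranylidene)propan-2-one (Wittig reaction), which returns to the route at 19.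

Step 6. The most likely failure is erosion of the C3/C4 relationship through leakage to the non-chelated enolate or to a boat transition state. The Z series also rearranges slowly, so the ketene acetal may decompose first. The fallback separates the two stereocenters. It sets out from 7, which undergoes Johnson–Claisen rearrangement with triethyl orthoacetate and a trace of propionic acid to the ester F7; C4 is set by chirality transfer alone, with no enolate geometry involved. The potassium enolate of F7 (KN(SiMe3)2, THF, −78 °C) is hydroxylated with 2-(phenylsulfonyl)-3-phenyloxaziridine, expected to enter anti to the aryl group, giving the hydroxy ester F8. Benzylation with benzyl bromide and Ag2O gives the benzyl ether ester F9, and LiAlH4 reduction of F9 returns to the route at 12.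

Step 9. The most likely failure is poor facial selectivity, because THF carried in with the Grignard reagent competes with the benzyloxy group for magnesium and opens a non-chelated pathway. Enolisation of the aldehyde by the basic reagent is a second risk. The fallback moves the stereocontrol from the substrate to a reagent. It sets out from 17 (as its mixture of epimers at the carbinol carbon), which is oxidised with Dess–Martin periodinane to the aryl ketone F10. Reduction of F10 with BH3·SMe2 and (S)-2-methyl-CBS-oxazaborolidine, with the aryl group expected to act as the larger substituent, returns to the route at 17.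

Step 15. The most likely failure is ionisation at the electron-rich benzylic C2 in place of direct displacement, with loss of stereospecificity, elimination toward the enol ether, or slow closure because of crowding. The fallback changes the mechanism on purpose. It sets out from 28, which is cyclised with a catalytic sulfonic acid in CH2Cl2 at low temperature through the benzylic cation, under thermodynamic control that favours the diequatorial 2,3-trans chroman. It returns to the route at 29 and makes no new compound.

## Further compounds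

F1 | step 13 | (2S,3R,4E)-2-(benzyloxy)-3-[2,4-bis(benzyloxy)-3-methoxyphenyl]hex-4-enal dimethyl acetal | COc1c(OCc4ccccc4)ccc([C@@H](/C=C/C)[C@H](OCc4ccccc4)C(OC)OC)c1OCc4ccccc4
F2 | step 13 | (3E,5R,6S)-6-(benzyloxy)-5-[2,4-bis(benzyloxy)-3-methoxyphenyl]-7,7-dimethoxyhept-3-en-2-one | COc1c(OCc4ccccc4)ccc([C@@H](/C=C/C(C)=O)[C@H](OCc4ccccc4)C(OC)OC)c1OCc4ccccc4
F3 | step 13 | (3E,5R,6S)-6-(benzyloxy)-5-[2,4-bis(benzyloxy)-3-methoxyphenyl]-1-diazo-7,7-dimethoxyhept-3-en-2-one | COc1c(OCc4ccccc4)ccc([C@@H](/C=C/C(=O)C=[N+]=[N-])[C@H](OCc4ccccc4)C(OC)OC)c1OCc4ccccc4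
F4 | step 13 | 2-[(1R,2S)-2-(benzyloxy)-1-[2,4-bis(benzyloxy)-3-methoxyphenyl]-3,3-dimethoxypropyl]-5-(triisopropylsilyloxy)phenol | COc1c(OCc4ccccc4)ccc([C@@H](c3ccc(O[Si](C(C)C)(C(C)C)C(C)C)cc3O)[C@H](OCc4ccccc4)C(OC)OC)c1OCc4ccccc4
F5 | step 13 | (3S,4R)-3-(benzyloxy)-4-[2,4-bis(benzyloxy)-3-methoxyphenyl]-7-(triisopropylsilyloxy)chroman-2-ol (both anomers) | COc1c(OCc4ccccc4)ccc([C@H]2c3ccc(O[Si](C(C)C)(C(C)C)C(C)C)cc3OC(O)[C@H]2OCc4ccccc4)c1OCc4ccccc4
F6 | step 11 | (2R,3S,4S)-3-(benzyloxy)-4-[3,4-bis(benzyloxy)phenyl]-2-[2,4-bis(benzyloxy)-3-methoxyphenyl]-4-(triethylsilyloxy)butanal | COc1c(OCc4ccccc4)ccc([C@@H](C=O)[C@H](OCc4ccccc4)[C@@H](O[Si](CC)(CC)CC)c3ccc(OCc4ccccc4)c(OCc4ccccc4)c3)c1OCc4ccccc4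
F7 | step 6 | ethyl (3R,4E)-3-[2,4-bis(benzyloxy)-3-methoxyphenyl]hex-4-enoate | COc1c(OCc4ccccc4)ccc([C@@H](/C=C/C)CC(=O)OCC)c1OCc4ccccc4
F8 | step 6 | ethyl (2S,3R,4E)-3-[2,4-bis(benzyloxy)-3-methoxyphenyl]-2-hydroxyhex-4-enoate | COc1c(OCc4ccccc4)ccc([C@@H](/C=C/C)[C@H](O)C(=O)OCC)c1OCc4ccccc4
F9 | step 6 | ethyl (2S,3R,4E)-2-(benzyloxy)-3-[2,4-bis(benzyloxy)-3-methoxyphenyl]hex-4-enoate | COc1c(OCc4ccccc4)ccc([C@@H](/C=C/C)[C@H](OCc4ccccc4)C(=O)OCC)c1OCc4ccccc4
F10 | step 9 | (2S,3R,4E)-2-(benzyloxy)-1-[3,4-bis(benzyloxy)phenyl]-3-[2,4-bis(benzyloxy)-3-methoxyphenyl]hex-4-en-1-one | COc1c(OCc4ccccc4)ccc([C@@H](/C=C/C)[C@H](OCc4ccccc4)C(=O)c3ccc(OCc4ccccc4)c(OCc4ccccc4)c3)c1OCc4ccccc4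
F0 | step 15 | none | none
A1 | alternative 1 | (3S,4R)-3,7-bis(benzyloxy)-4-[2,4-bis(benzyloxy)-3-methoxyphenyl]chroman-2-one (3,4-cis) | COc1c(OCc4ccccc4)ccc([C@H]2c3ccc(OCc4ccccc4)cc3OC(=O)[C@H]2OCc4ccccc4)c1OCc4ccccc4
A2 | alternative 1 | 3-(benzyloxy)-6-[[2,4-bis(benzyloxy)-3-methoxyphenyl]methylidene]cyclohexa-2,4-dien-1-one (ortho-quinone methide) | O=C1C=C(OCc2ccccc2)C=CC1=Cc1ccc(OCc2ccccc2)c(OC)c1OCc1ccccc1
A3 | alternative 2 | (2R,3S,4R)-7-(benzyloxy)-2-[3,4-bis(benzyloxy)phenyl]-4-[3-methoxy-2,4-bis(pivaloyloxy)phenyl]chroman-3-ol | COc1c(OC(=O)C(C)(C)C)ccc([C@H]2c3ccc(OCc4ccccc4)cc3O[C@H](c3ccc(OCc4ccccc4)c(OCc4ccccc4)c3)[C@H]2O)c1OC(=O)C(C)(C)C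
A4 | alternative 2 | (2S,3S)-2-[3-methoxy-2,4-bis(pivaloyloxy)phenyl]-3-[(R)-[3-(benzyloxy)phenoxy][3,4-bis(benzyloxy)phenyl]methyl]oxirane (cis-epoxide) | COc1c(OC(=O)C(C)(C)C)ccc([C@@H]2O[C@@H]2[C@H](Oc2cccc(OCc3ccccc3)c2)c2ccc(OCc3ccccc3)c(OCc3ccccc3)c2)c1OC(=O)C(C)(C)C
A5 | alternative 3 | (2R,3S,4R)-3,7-bis(benzyloxy)-2-[3,4-bis(benzyloxy)phenyl]-4-[2,4-bis(benzyloxy)-3-methoxyphenyl]chromane | COc1c(OCc4ccccc4)ccc([C@H]2c3ccc(OCc4ccccc4)cc3O[C@H](c3ccc(OCc4ccccc4)c(OCc4ccccc4)c3)[C@H]2OCc4ccccc4)c1OCc4ccccc4
A6 | alternative 3 | (1R,2S,3S)-2-(benzyloxy)-3-[4-(benzyloxy)-2-bromophenyl]-1-[3,4-bis(benzyloxy)phenyl]-3-[2,4-bis(benzyloxy)-3-methoxyphenyl]propan-1-ol | COc1c(OCc4ccccc4)ccc([C@@H](c3ccc(OCc4ccccc4)cc3Br)[C@H](OCc4ccccc4)[C@H](O)c3ccc(OCc4ccccc4)c(OCc4ccccc4)c3)c1OCc4ccccc4
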